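**Retrosynthetic overview**
1. Feature: in ring A (a pentasubstituted, resorcinol-type arene) the ether carbon C4a and the carboxyl-bearing carbon C11a are neighbours. Their oxygens O5 and O10 sit on the adjacent carbons C7 and C6 of ring C, so this catechol can hold a ketene alpha carbon and an ynol ether carbon where the C4a–C11a bond must form.
2. Endgame: the C4 formyl group comes from CH2OH (MnO2), which comes from CH2OTBS (fluoride).
3. Key disconnection: rings A and B are opened together to a 2-diazo-3-oxo ester on O6 and a 3-silyloxypropynyl ether on O7. Forward, a Wolff shift is followed by [2+2] addition (C4a–C11a, C3–C4) and 6π closure (C2–C3).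
4. The precursor is joined at low temperature from a 6-O-TIPS 7-ynol ether (CuI coupling of the 7-phenol with a 1,1-dibromoalkene) and a preformed diazo keto acid, because a free 6-OH beside the ynol ether would add to it.
5. Ring order: C is bought (2-methoxy-6-methylphenol, then para-oxygenated), D follows by acylation/oxa-Michael closure with 3-methylbut-2-enoic acid, and B and A form in one operation.

Key step: step 12

Remark: rings A and B carry depsidone numbering (C1 CH3, C2 H, C3 OH, C4 CHO, C4a, O5, O10, C11 carbonyl, C11a). Rings C and D carry chroman-4-one numbering (O6 = O10, O7 = O5). The target has no stereocentre, and the only isolated chiral compound (17) is racemic and loses its centre in step 9.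

Step 1
Reactants: 1 2-methoxy-6-methylphenol
Product: 3 2-methoxy-6-methylbenzene-1,4-diol, via 2-methoxy-6-methyl-1,4-benzoquinone 2 (not isolated)
Conditions: O2 (1 atm), Co(salen) (5 mol %), DMF, rt; then aq Na2S2O4, EtOAc, rt
Reagents that add atoms: dioxygen, O=O
Why: Co(salen)-catalysed aerobic oxidation of a 2,6-disubstituted phenol with a free para position is a standard phenol-to-para-quinone oxidation, and dithionite reduction in the work-up should deliver the hydroquinone with the third ring C oxygen fixed para to the original OH.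

Step 2
Reactants: 3 2-methoxy-6-methylbenzene-1,4-diol; 4 3-methylbut-2-enoic acid
Product: 6 6-hydroxy-7-methoxy-2,2,5-trimethylchroman-4-one, via ortho-hydroxyaryl enone 5 (not isolated)
Conditions: P2O5/MeSO3H (1:10 w/w), N2, 70 °C
Reagents that add atoms: none
Why: Friedel–Crafts acylation followed by oxa-Michael closure (one-pot chromanone synthesis): only the 4-OH has free ortho positions, the one para to OMe and next to CH3 should be acylated as in orcinol-type arenes while the site between OH and OMe is the disfavoured one of a resorcinol ether, and the dehydrating medium favours the acylium path over alkene protonation that would lead to a 4,4-dimethylchroman-2-one.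

Step 3
Reactants: 6 6-hydroxy-7-methoxy-2,2,5-trimethylchroman-4-one
Product: 7 6,7-dihydroxy-2,2,5-trimethylchroman-4-one
Conditions: BBr3 (2.5 equiv), CH2Cl2, −78 to 0 °C; then H2O
Reagents that add atoms: none
Why: BBr3 cleavage of an aryl methyl ether, helped here by the free 6-OH, which first binds boron and holds it next to the methoxy oxygen, so that the low temperature should spare the ring D ether oxygen, which is deactivated as part of a vinylogous ester.

Step 4
Reactants: 7 6,7-dihydroxy-2,2,5-trimethylchroman-4-one
Product: 8 2,2,5-trimethyl-6,7-bis(triisopropylsilyloxy)chroman-4-one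
Conditions: TIPSOTf (2.5 equiv), 2,6-lutidine, CH2Cl2, 0 °C to rt
Reagents that add atoms: triisopropylsilyl triflate, CC(C)[Si](OS(=O)(=O)C(F)(F)F)(C(C)C)C(C)C
Why: Standard O-silylation, with the silyl triflate chosen because O6 lies between the C5 methyl group and O7.

Step 5
Reactants: 8 2,2,5-trimethyl-6,7-bis(triisopropylsilyloxy)chroman-4-one
Product: 9 7-hydroxy-2,2,5-trimethyl-6-(triisopropylsilyloxy)chroman-4-one
Conditions: TBAF/AcOH (1:1, 1.05 equiv), THF, −20 °C
Reagents that add atoms: none
Why: Selective fluoride desilylation: the O7–Si bond is para to the C4 ketone, so it releases the better leaving phenoxide and has only one bulky neighbour, whereas O6–Si is shielded on both sides, and the acetic acid buffer protonates the 7-phenoxide at once so that silyl migration and a second cleavage are held back.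

Step 6
Reactants: 10 (tert-butyldimethylsilyloxy)acetaldehyde
Product: 11 tert-butyl[(3,3-dibromoprop-2-en-1-yl)oxy]dimethylsilane
Conditions: CBr4, PPh3, CH2Cl2, 0 °C
Reagents that add atoms: carbon tetrabromide, BrC(Br)(Br)Br
Why: Ramirez dibromo-olefination (first stage of the Corey–Fuchs sequence), which works on alpha-silyloxy aldehydes at 0 °C without loss of the TBS group.

Step 7
Reactants: 9 7-hydroxy-2,2,5-trimethyl-6-(triisopropylsilyloxy)chroman-4-one; 11 tert-butyl[(3,3-dibromoprop-2-en-1-yl)oxy]dimethylsilane
Product: 13 7-{[3-(tert-butyldimethylsilyloxy)prop-1-yn-1-yl]oxy}-2,2,5-trimethyl-6-(triisopropylsilyloxy)chroman-4-one, via (Z)-bromo enol ether 12 (not isolated)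
Conditions: CuI (10 mol %), 2,2'-bipyridine (20 mol %), K3PO4, toluene, 110 °C; then KOtBu, 1,4-dioxane, rt, short contact
Reagents that add atoms: none
Why: Known copper-catalysed Ullmann-type C–O coupling of a phenol at the less hindered C–Br bond of a 1,1-dibromoalkene followed by anti dehydrobromination of the (Z)-bromo enol ether to the aryl ynol ether; O6 must be capped because a free neighbouring OH would close onto the bromo enol ether or the ynol ether to a 2-alkylidene-1,3-benzodioxole, and a 6-to-7 silyl shift is unproductive since the 7-phenoxide is both the more stable anion and the less hindered nucleophile.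

Step 8
Reactants: 14 tert-butyl diazoacetate; 15 methacrolein
Product: 17 tert-butyl 2-diazo-3-hydroxy-4-methylpent-4-enoate (racemic), via tert-butyl lithiodiazoacetate 16 (not isolated)
Conditions: LDA, THF, −78 °C; then 15, −78 °C; AcOH quench
Reagents that add atoms: none
Why: Aldol-type 1,2-addition of a lithiated diazoacetate to an enal at −78 °C, fast enough to outrun dipolar cycloaddition to the C=C bond; the new carbinol centre forms as a racemate and is removed in step 9.

Step 9
Reactants: 17 tert-butyl 2-diazo-3-hydroxy-4-methylpent-4-enoate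
Product: 18 tert-butyl 2-diazo-4-methyl-3-oxopent-4-enoate
Conditions: 2-iodoxybenzoic acid (IBX), DMSO, rt
Reagents that add atoms: none
Why: IBX oxidation of a beta-hydroxy-alpha-diazo ester to the alpha-diazo-beta-keto ester is an established reaction that leaves the diazo group and the alkene untouched, and this order avoids the free 4-methyl-3-oxopent-4-enoate, which self-condenses by Michael addition under the basic conditions of a diazo transfer.

Step 10
Reactants: 18 tert-butyl 2-diazo-4-methyl-3-oxopent-4-enoate
Product: 19 2-diazo-4-methyl-3-oxopent-4-enoic acid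
Conditions: TFA/CH2Cl2 (1:4), 0 °C to rt
Reagents that add atoms: none
Why: Acidolysis of a tert-butyl ester (E1 loss of isobutene); a diazo carbon flanked by two carbonyl groups is too weakly basic to be protonated by TFA, and the acid is used promptly to forestall decarboxylation.

Step 11
Reactants: 13 7-{[3-(tert-butyldimethylsilyloxy)prop-1-yn-1-yl]oxy}-2,2,5-trimethyl-6-(triisopropylsilyloxy)chroman-4-one; 19 2-diazo-4-methyl-3-oxopent-4-enoic acid
Product: 22 7-{[3-(tert-butyldimethylsilyloxy)prop-1-yn-1-yl]oxy}-2,2,5-trimethyl-4-oxochroman-6-yl 2-diazo-4-methyl-3-oxopent-4-enoate, via diazo keto acid chloride 20 (not isolated), via sulfonium phenoxide 21 (not isolated)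
Conditions: flask A: 19, 1-chloro-N,N,2-trimethylprop-1-en-1-amine, CH2Cl2, 0 °C; flask B: 13, tris(dimethylamino)sulfonium difluorotrimethylsilicate (TASF, 1.05 equiv), THF/MeCN, −20 °C; A into B, −40 to 0 °C
Reagents that add atoms: none
Why: Fluoride desilylation and O-acylation in one pot: the aryl O–Si bond is cleaved far faster than the primary alkyl O–Si bond, the phenoxide set free in an aprotic medium cannot complete 5-exo addition to the ynol ether for want of a proton, and it is acylated at once by the acid chloride made under neutral conditions, so the ynol ether sees neither acid nor heat.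

Step 12
Reactants: 22 7-{[3-(tert-butyldimethylsilyloxy)prop-1-yn-1-yl]oxy}-2,2,5-trimethyl-4-oxochroman-6-yl 2-diazo-4-methyl-3-oxopent-4-enoate
Product: 27 4-(tert-butyldimethylsilyloxymethyl) analogue of mollicellin B (CH2OTBS in place of CHO), via vinylketene 23 (not isolated), via fused cyclobutenone 24 (not isolated), via dienylketene 25 (not isolated), via cyclohexadienone 26 (not isolated)
Conditions: syringe-pump addition of 22 (toluene) to o-xylene at reflux (144 °C), Ar, base-washed glassware, final ca. 1 mM; then 2 h at reflux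
Reagents that add atoms: none
Why: Proposed new method: dropping 22 into hot xylene should expel N2 with 1,2-shift of the isopropenyl group (Wolff rearrangement, the ketone substituent migrating in preference to aryloxy and making C11a–C1) to give the (aryloxycarbonyl)(isopropenyl)ketene 23, whose carbonyl carbon is attacked by the nucleophilic alkyne carbon bearing CH2OTBS while its alpha carbon bonds to the oxygen-bearing alkyne carbon, giving the 4-vinylcyclobutenone 24, after which conrotatory 4π opening to 25, disrotatory 6π closure to 26 and tautomerisation should give phenol 27. The closest known reaction type is the Danheiser benzannulation of Wolff-derived vinylketenes with alkynyl ethers, which is known only intermolecularly and without an ester group on the ketene. Ring B closes in the [2+2] step as the seven-membered ring of a bicyclo[5.2.0] system, by formation of C4a–C11a across the five-atom tether O5–C7–C6–O10–C11, and ring A closes in the 6π electrocyclisation by formation of C2–C3 after C3–C4 has been made in the [2+2] step. No stereocentre remains: the quaternary carbon of 24 is racemic and is erased on ring opening, where the cis geometry that ring B forces on the C4a=C11a double bond places the ketene and isopropenyl groups on the same side, as the 6π closure requires. The regiochemistry (OH, CH2OTBS, ether, ester, CH3, H around ring A) is set by the polarisation of the ynol ether and is the only mode the tether allows, because oxa-[4+2] addition of the acylketene would give a pyran-4-one bridged across its 2- and 6-positions by the four-atom catechol unit and a vinylketene [4+2] addition a para-bridged arene, both too strained to form. High temperature, slow addition and high dilution favour the entropically easy loss of N2 over intramolecular dipolar addition of the diazo group to the alkyne and keep capture of 23 by product phenol or by a second ketene slow.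

Step 13
Reactants: 27 4-(tert-butyldimethylsilyloxymethyl) analogue of mollicellin B
Product: 28 4-(hydroxymethyl) analogue of mollicellin B (salicyl alcohol)
Conditions: HF·pyridine, THF, 0 °C to rt
Reagents that add atoms: none
Why: Fluoride-driven Si–O cleavage, with weakly acidic HF·pyridine chosen over basic TBAF so that the aryl ester of ring B is not opened.

Step 14
Reactants: 28 4-(hydroxymethyl) analogue of mollicellin B
Product: 29 mollicellin B
Conditions: MnO2 (activated, excess), CH2Cl2, rt
Reagents that add atoms: none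
Why: MnO2 oxidation of a benzylic (salicyl) alcohol, which stops at the hydrogen-bonded salicylaldehyde and leaves the phenol, ester and ketone untouched.

**Compound list**
1 | 2-methoxy-6-methylphenol | COc1cccc(C)c1O | starting material
2 | 2-methoxy-6-methyl-1,4-benzoquinone | COC1=CC(=O)C=C(C)C1=O | intermediate
3 | 2-methoxy-6-methylbenzene-1,4-diol | COc1cc(O)cc(C)c1O | intermediate
4 | 3-methylbut-2-enoic acid | CC(C)=CC(=O)O | starting material
5 | 1-(3,6-dihydroxy-4-methoxy-2-methylphenyl)-3-methylbut-2-en-1-one | CC(C)=CC(=O)c1c(C)c(O)c(OC)cc1O | intermediate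
6 | 6-hydroxy-7-methoxy-2,2,5-trimethylchroman-4-one | COc1cc2OC(C)(C)CC(=O)c2c(C)c1O | intermediate
7 | 6,7-dihydroxy-2,2,5-trimethylchroman-4-one | Cc1c(O)c(O)cc2OC(C)(C)CC(=O)c12 | intermediate
8 | 2,2,5-trimethyl-6,7-bis(triisopropylsilyloxy)chroman-4-one | Cc1c(O[Si](C(C)C)(C(C)C)C(C)C)c(O[Si](C(C)C)(C(C)C)C(C)C)cc2OC(C)(C)CC(=O)c12 | intermediate
9 | 7-hydroxy-2,2,5-trimethyl-6-(triisopropylsilyloxy)chroman-4-one | Cc1c(O[Si](C(C)C)(C(C)C)C(C)C)c(O)cc2OC(C)(C)CC(=O)c12 | intermediate
10 | (tert-butyldimethylsilyloxy)acetaldehyde | O=CCO[Si](C)(C)C(C)(C)C | starting material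
11 | tert-butyl[(3,3-dibromoprop-2-en-1-yl)oxy]dimethylsilane | BrC(Br)=CCO[Si](C)(C)C(C)(C)C | intermediate
12 | 7-{[(Z)-1-bromo-3-(tert-butyldimethylsilyloxy)prop-1-en-1-yl]oxy}-2,2,5-trimethyl-6-(triisopropylsilyloxy)chroman-4-one | Cc1c(O[Si](C(C)C)(C(C)C)C(C)C)c(O/C(Br)=C/CO[Si](C)(C)C(C)(C)C)cc2OC(C)(C)CC(=O)c12 | intermediate
13 | 7-{[3-(tert-butyldimethylsilyloxy)prop-1-yn-1-yl]oxy}-2,2,5-trimethyl-6-(triisopropylsilyloxy)chroman-4-one | Cc1c(O[Si](C(C)C)(C(C)C)C(C)C)c(OC#CCO[Si](C)(C)C(C)(C)C)cc2OC(C)(C)CC(=O)c12 | intermediate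
14 | tert-butyl diazoacetate | CC(C)(C)OC(=O)C=[N+]=[N-] | starting material
15 | methacrolein | C=C(C)C=O | starting material
16 | tert-butyl lithiodiazoacetate | [Li]C(=[N+]=[N-])C(=O)OC(C)(C)C | intermediate
17 | tert-butyl 2-diazo-3-hydroxy-4-methylpent-4-enoate (racemic) | C=C(C)C(O)C(=[N+]=[N-])C(=O)OC(C)(C)C | intermediate
18 | tert-butyl 2-diazo-4-methyl-3-oxopent-4-enoate | C=C(C)C(=O)C(=[N+]=[N-])C(=O)OC(C)(C)C | intermediate
19 | 2-diazo-4-methyl-3-oxopent-4-enoic acid | C=C(C)C(=O)C(=[N+]=[N-])C(=O)O | intermediate
20 | 2-diazo-4-methyl-3-oxopent-4-enoyl chloride | C=C(C)C(=O)C(=[N+]=[N-])C(=O)Cl | intermediate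
21 | tris(dimethylamino)sulfonium 7-{[3-(tert-butyldimethylsilyloxy)prop-1-yn-1-yl]oxy}-2,2,5-trimethyl-4-oxochroman-6-olate | Cc1c([O-])c(OC#CCO[Si](C)(C)C(C)(C)C)cc2OC(C)(C)CC(=O)c12.CN(C)[S+](N(C)C)N(C)C | intermediate
22 | 7-{[3-(tert-butyldimethylsilyloxy)prop-1-yn-1-yl]oxy}-2,2,5-trimethyl-4-oxochroman-6-yl 2-diazo-4-methyl-3-oxopent-4-enoate (key-step precursor) | C=C(C)C(=O)C(=[N+]=[N-])C(=O)Oc1c(C)c2C(=O)CC(C)(C)Oc2cc1OC#CCO[Si](C)(C)C(C)(C)C | intermediate
23 | (aryloxycarbonyl)(isopropenyl)ketene on O6, ynol ether on O7 | C=C(C)C(=C=O)C(=O)Oc1c(C)c2C(=O)CC(C)(C)Oc2cc1OC#CCO[Si](C)(C)C(C)(C)C | intermediate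
24 | bicyclo[5.2.0] [2+2] adduct: cyclobutenone fused to ring B, quaternary carbon bearing isopropenyl and the C11 carbonyl (racemic) | O=C1C(CO[Si](C)(C)C(C)(C)C)=C2Oc3cc4OC(C)(C)CC(=O)c4c(C)c3OC(=O)C12C(C)=C | intermediate
25 | ring B dienylketene: C4a bears C(CH2OTBS)=C=O, C11a bears isopropenyl | O=C=C(CO[Si](C)(C)C(C)(C)C)C1=C(C(C)=C)C(=O)Oc2c(C)c3C(=O)CC(C)(C)Oc3cc2O1 | intermediate
26 | cyclohexa-2,4-dienone tautomer of 27 (C2 is CH2, C3 is C=O) | O=C1CC(C)=C2C(=O)Oc3c(C)c4C(=O)CC(C)(C)Oc4cc3OC2=C1CO[Si](C)(C)C(C)(C)C | intermediate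
27 | 4-(tert-butyldimethylsilyloxymethyl) analogue of mollicellin B (key-step product) | Cc1cc(O)c(CO[Si](C)(C)C(C)(C)C)c2c1C(=O)Oc1c(cc3c(c1C)C(=O)CC(C)(C)O3)O2 | intermediate
28 | 4-(hydroxymethyl) analogue of mollicellin B | Cc1cc(O)c(CO)c2c1C(=O)Oc1c(cc3c(c1C)C(=O)CC(C)(C)O3)O2 | intermediate
29 | mollicellin B | Cc1cc(O)c(C=O)c2c1C(=O)Oc1c(cc3c(c1C)C(=O)CC(C)(C)O3)O2 | target

**Step count**
Total steps: 14. Longest linear sequence: 10 (steps 1–5, 7, 11–14, from 1).

**Steps most likely to fail**

1. Step 12 (the labelled step).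
   - Risk: the ester has to turn into its less favoured E conformation before the ketene can reach the alkyne. Ring closure may therefore be outrun by capture of the ketene by product phenol, by ketene dimerisation, or by dipolar addition of the diazo group to the alkyne before nitrogen is lost.
   - Fallback, from 9 back to 29, in the classical depsidone order (diaryl ether, then lactone, then formyl group): orsellinic acid is dibenzylated (BnBr, K2CO3, DMF) to benzyl 4-(benzyloxy)-2-hydroxy-6-methylbenzoate F1. Its chelated OH is converted (Tf2O, pyridine) into the aryl triflate F2. Palladium-catalysed diaryl ether coupling of F2 with 9 (Pd(OAc)2, tBuXPhos, K3PO4, toluene, 100 °C) should give the diaryl ether F3. TBAF then frees the 6-OH to give the hydroxy ester F4, and hydrogenolysis (H2, Pd/C) removes both benzyl groups to give the dihydroxy acid F5. Carbodiimide lactonisation at high dilution closes ring B to 4-deformyl mollicellin B F6. Rieche formylation (Cl2CHOMe, TiCl4, CH2Cl2) at C4, the position between the C3 OH and O5, gives 29.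

2. Step 7.
   - Risk: the long heating with base and the KOtBu stage may cause loss of the TIPS group followed by closure of O6 onto the new C–O unit. They may also cause propargyl-to-allenyl isomerisation of the ynol ether, or retro-oxa-Michael opening of ring D.
   - Fallback, from 9 back to 13, by the alpha-aryloxy ketone/enol triflate route, in which the triple bond is made at −78 °C: 1,3-dihydroxyacetone is monosilylated (TBSCl, imidazole) to 1-(tert-butyldimethylsilyloxy)-3-hydroxypropan-2-one F7. Mitsunobu etherification with 9 (PPh3, DIAD, THF) gives the aryloxy ketone F8. Deprotonation at the more acidic ArOCH2 position and triflation (LiHMDS, PhNTf2, THF, −78 °C) gives the (Z)-enol triflate F9. Anti elimination (KOtBu, THF, −78 °C, minutes) gives 13.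

3. Step 11.
   - Risk: acylation of the doubly flanked phenoxide by the bulky, resonance-deactivated diazo acyl chloride may be slow. That would leave time for loss of the primary TBS group, for proton-triggered 5-exo closure onto the ynol ether, or for decay of the acid chloride.
   - Fallback, from 13 back to 22, building the side chain on the oxygen from small reactive pieces: the phenoxide made as in step 11 is quenched with bromoacetyl bromide to give the bromoacetate F10. N,N'-ditosylhydrazine and DBU (THF, 0 °C) convert it into the aryl diazoacetate F11. DBU-catalysed aldol addition to 15 (MeCN, 0 °C) gives the racemic beta-hydroxy diazo ester F12. MnO2 oxidation of this allylic alcohol gives 22.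

**Further compounds**
F1 | step 12 | benzyl 4-(benzyloxy)-2-hydroxy-6-methylbenzoate | Cc1cc(OCc2ccccc2)cc(O)c1C(=O)OCc1ccccc1
F2 | step 12 | benzyl 4-(benzyloxy)-6-methyl-2-(trifluoromethylsulfonyloxy)benzoate | Cc1cc(OCc2ccccc2)cc(OS(=O)(=O)C(F)(F)F)c1C(=O)OCc1ccccc1
F3 | step 12 | benzyl 4-(benzyloxy)-6-methyl-2-{[2,2,5-trimethyl-4-oxo-6-(triisopropylsilyloxy)chroman-7-yl]oxy}benzoate | Cc1cc(OCc2ccccc2)cc(Oc2cc3OC(C)(C)CC(=O)c3c(C)c2O[Si](C(C)C)(C(C)C)C(C)C)c1C(=O)OCc1ccccc1
F4 | step 12 | benzyl 4-(benzyloxy)-2-[(6-hydroxy-2,2,5-trimethyl-4-oxochroman-7-yl)oxy]-6-methylbenzoate | Cc1cc(OCc2ccccc2)cc(Oc2cc3OC(C)(C)CC(=O)c3c(C)c2O)c1C(=O)OCc1ccccc1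
F5 | step 12 | 4-hydroxy-2-[(6-hydroxy-2,2,5-trimethyl-4-oxochroman-7-yl)oxy]-6-methylbenzoic acid | Cc1cc(O)cc(Oc2cc3OC(C)(C)CC(=O)c3c(C)c2O)c1C(=O)O
F6 | step 12 | 4-deformyl mollicellin B | Cc1cc(O)cc2c1C(=O)Oc1c(cc3c(c1C)C(=O)CC(C)(C)O3)O2
F7 | step 7 | 1-(tert-butyldimethylsilyloxy)-3-hydroxypropan-2-one | OCC(=O)CO[Si](C)(C)C(C)(C)C
F8 | step 7 | 7-[3-(tert-butyldimethylsilyloxy)-2-oxopropoxy]-2,2,5-trimethyl-6-(triisopropylsilyloxy)chroman-4-one | Cc1c(O[Si](C(C)C)(C(C)C)C(C)C)c(OCC(=O)CO[Si](C)(C)C(C)(C)C)cc2OC(C)(C)CC(=O)c12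
F9 | step 7 | (Z)-3-(tert-butyldimethylsilyloxy)-1-{[2,2,5-trimethyl-4-oxo-6-(triisopropylsilyloxy)chroman-7-yl]oxy}prop-1-en-2-yl triflate | Cc1c(O[Si](C(C)C)(C(C)C)C(C)C)c(O/C=C(\OS(=O)(=O)C(F)(F)F)CO[Si](C)(C)C(C)(C)C)cc2OC(C)(C)CC(=O)c12
F10 | step 11 | 7-{[3-(tert-butyldimethylsilyloxy)prop-1-yn-1-yl]oxy}-2,2,5-trimethyl-4-oxochroman-6-yl bromoacetate | Cc1c(OC(=O)CBr)c(OC#CCO[Si](C)(C)C(C)(C)C)cc2OC(C)(C)CC(=O)c12
F11 | step 11 | 7-{[3-(tert-butyldimethylsilyloxy)prop-1-yn-1-yl]oxy}-2,2,5-trimethyl-4-oxochroman-6-yl diazoacetate | Cc1c(OC(=O)C=[N+]=[N-])c(OC#CCO[Si](C)(C)C(C)(C)C)cc2OC(C)(C)CC(=O)c12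
F12 | step 11 | 7-{[3-(tert-butyldimethylsilyloxy)prop-1-yn-1-yl]oxy}-2,2,5-trimethyl-4-oxochroman-6-yl 2-diazo-3-hydroxy-4-methylpent-4-enoate (racemic) | Cc1c(OC(=O)C(=[N+]=[N-])C(O)C(C)=C)c(OC#CCO[Si](C)(C)C(C)(C)C)cc2OC(C)(C)CC(=O)c12
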